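All runs are calculated on assumed constants.

In the dawn run the D charged stays accounted for as D or as Z: at the last reading 64.9% and 36.2% add up to 101%, within the scatter.

| flask | D | L | remark | time |
|---|---|---|---|---|
| dawn | 0.36 M | 0.23 M | run made earlier |  |
| spring | 0.36 M | 0.51 M | run made earlier |  |
| flask | 0.36 M | 0.342 M |  | 4.0 d |

- dawn (time / d: Z / %, D / %): 0.208: 63.7, 35.6; 0.333: 64.0, 35.2; 0.625: 64.8, 36.7; 1.25: 64.0, 37.1; 2.50: 64.9, 36.2
- spring (time / d: Z / %, D / %): 0.208: 98.8, 0; 0.333: 99.2, 2.8; 0.625: 100.6, 1.6; 1.25: 98.8, 0; 2.50: 99.2, 0.5

(scatter of a reading: 1 percentage point)

- why nothing more happens at 4.0 d, or that something still does (L has run out first / forward and back rates have come level / it is still moving / all of D has reacted)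
- Z at 4.0 d, in percent of the D charged
- amount of Z if the flask were left three thousand times as long, in percent of the D charged

- a reading or a percentage of Z counts all its forms, free or not
- the reaction counts as stopped when no species that holds the D changes by six tenths of a point or more over the second half of the time

Here is the puzzle. By 0.208 d the dawn run stands still with Z at 63.7% and D at 35.6%, yet the spring run, from the same 0.36 M of D, already shows 98.8% of Z. Why does D that can plainly react sit idle at dawn?

We reckon it in three steps.

1. Dawn's L per D is 63.9%, which matches its Z readings within the scatter, and the unmatched rest, 36.1%, matches its D readings likewise. So one L makes one Z, and L is the limiting reagent at dawn. In spring the ratio is 1.42, above one, so there L outlasts D.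

2. Call the ceiling the Z, in percent of the D charged, that the L charge allows when L per D is below one. For the flask it is 95.0%.

3. Does the flask reach it in time? We take the rate as going with [D][L]. Late on, [D] sits near the excess of D, so L falls in a pseudo-first-order tail whose pace goes with that excess. The flask's excess, 0.0180 M, is smaller than dawn's 0.130 M by a factor of 7.22. Dawn's tail was over by 0.208 d, so we estimate that the flask's should be over by about 1.50 d, earlier than 4.0 d. We commit to the ceiling.

The forecast gives 95% at the asked time and 95% in the long run, with the answer "L has run out first", and holds that “conversion is finished well before 4 d”.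

The flask gives 95.0% of Z at 4.0 d and 95.0% in the long run, with the answer "L has run out first": the ceiling of 95.0% is met, with 0% of its L left. At that time 22.8% of the D charged stands as crystals G, counted in Z, and the low solubility of Z leaves the amount of Z unchanged.

    G ⇌ Z, rate k1*(cs1 - [Z]) while solid is left; crystals form when [Z] > cs1 (solubility = 0.260 M, k = 0.0170 s⁻¹)
    D + L → Z (k = 1.80 × 10⁻⁶ L mol⁻¹ s⁻¹)
    D + L + Z → 2 Z (k = 0.0130 L² mol⁻² s⁻¹)

With D raised to 0.90 M and L held, the ceiling falls to 38.0%, and that neighbour flask gives 38.0% of Z, with 62.0% of its D left.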